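Two questions stand here, and one number answers both: how G and Z divide what they take from X as Q is varied.

| setting | beta | epsilon | ochre | violet | red |
|---|---|---|---|---|---|
| X | 0.014 M | 0.014 M | 0.014 M | 0.014 M | 0.014 M |
| J | 5.4 mM (held) | 5.4 mM (held) | 5.4 mM (held) | 5.4 mM (held) | 5.4 mM (held) |
| Q | 0.44 mM | 4.3 mM | 0.300 mM | 1.00 mM | 3.00 mM |
| L | 3.2 mol% | 3.2 mol% | 3.2 mol% | 3.2 mol% | 3.2 mol% |
| remark | run made earlier | run made earlier |  |  |  |
| time |  |  | 20 h | 20 h | 20 h |

| run | time / h | G / % | Z / % | X / % |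
|---|---|---|---|---|
| beta | 3.00 | 3.4 | 3.9 | 91.7 |
| beta | 6.00 | 7.6 | 11.9 | 79.3 |
| beta | 10.0 | 14.1 | 19.6 | 63.5 |
| beta | 12.0 | 17.5 | 24.3 | 56.8 |
| beta | 15.0 | 20.5 | 29.4 | 47.9 |
| beta | 20.0 | 25.8 | 35.9 | 34.9 |
| epsilon | 3.00 | 3.4 | 4.7 | 83.3 |
| epsilon | 6.00 | 7.8 | 10.1 | 66.2 |
| epsilon | 10.0 | 12.2 | 17.7 | 49.3 |
| epsilon | 12.0 | 14.7 | 21.0 | 42.2 |
| epsilon | 15.0 | 17.3 | 24.4 | 33.8 |
| epsilon | 20.0 | 22.0 | 31.6 | 24.4 |

(each reading ± 0.5 percentage points)

1. share of G in all that became G or Z for ochre, violet, red, in this order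
2. the course of these numbers from the first flask to the last (rises all the way / rises, then falls / falls, then rises / falls all the way / hardly changes)

- the numbers in the tables scatter by 0.5 percentage points (one standard deviation)
- at the start none of J is in solution
- "hardly changes" means that all values lie within two and a half points (for a concentration: within two and a half percent of the largest)

I compare two amounts at 20.0 h, the Z formed and the G formed. Their quotient is the branching ratio b, Z over G, a selectivity factor, and the asked share follows from it: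

b(beta) = 35.9 % / 25.8 % = 1.39

b(epsilon) = 31.6 % / 22.0 % = 1.44

share = 1 / (1 + b), so 41.8 % in beta and 41.0 % in epsilon

Those shares differ by 0.80 percentage points, against a scatter of 0.5 points on each reading, while [Q] at the start differs by a factor of 9.77. Yet Q does act on the flask: the X missing from the balance at that time reads 3.40 % in beta and 22.0 % in epsilon, more with more Q. So I read Q as lowering G and Z together, and I commit to a flat row between those two shares, though ochre starts a little below beta in Q.

The forecast gives 41.5 %, 41.5 % and 41.5 %, so hardly changes, holding that “Q lowers the yield of G and Z but not their ratio”.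

The flasks give 42.0 %, 42.0 % and 42.0 %: hardly changes.

    X + D + L ⇌ L + G (K = 7400 M⁻¹, k = 13300 M⁻² h⁻¹)
    X + Q → E (k = 11.1 M⁻¹ h⁻¹)
    J ⇌ D, rate k3*(csat - [D]) (kL = 0.368 h⁻¹)
    X + D → Z (k = 8.16 M⁻¹ h⁻¹)

In ochre at 6.51 h, the step of X with D, the dissolved J, to Z uses D 1.4 times as fast as the forward step to G, and b as read from beta at 20.0 h is 1.39. Put into the share, that b gives 41.8 % against 42.0 % for ochre. In red at 20.0 h, E stands at 17.8 % against 1.87 % in ochre, and Z over G in red is 1.38.

(The data were computed for substances that don't exist; scatter was added.)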